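In both coumarin units (A, 7-hydroxy-6-aryloxy; B, 5-aryloxy-6,7-dihydroxy) the pyranone oxygen O1 is bonded to C8a, beside the C4a carbon that carries the C4–C3–C2 chain and para to the oxygenated C6: the pattern of an ortho-oxygenated cinnamate. Both O1–C8a bonds are therefore disconnected together, back to a diaryl ether bearing two E-acrylic acid arms and three methyl-protected phenols. A single flavin-photocatalysed aerobic operation should isomerise both alkenes and forge both aryl C–O bonds, closing the two pyranone rings. The precursor comes from an SNAr-derived dialdehyde by double Knoevenagel–Doebner condensation; global demethylation finishes the route.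

Key step: step 3

Remark: coumarin numbering is used for both units; 2-fluoro-3,4-dimethoxybenzaldehyde is assumed to be a purchasable fluoroarene, and methyl ethers are kept as phenol protection because they should resist the photo-oxidant.

**Route**

Step 1
Reactants: 1 isovanillin (3-hydroxy-4-methoxybenzaldehyde); 2 2-fluoro-3,4-dimethoxybenzaldehyde
Product: 3 3-(6-formyl-2,3-dimethoxyphenoxy)-4-methoxybenzaldehyde
Conditions: K2CO3 (2 equiv), DMA, 130 °C, N2
Reagents that add atoms: none
Why: Nucleophilic aromatic substitution by addition–elimination: the phenoxide of 1 attacks the fluorine-bearing carbon of 2, the ortho formyl group stabilises the Meisenheimer adduct and fluoride leaves, while the formyl group of 1 is meta to the phenoxide oxygen and so does not drain its nucleophilicity.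

Step 2
Reactants: 3 3-(6-formyl-2,3-dimethoxyphenoxy)-4-methoxybenzaldehyde; 4 malonic acid (one molecule per formyl group, two in all)
Product: 6 (2E)-3-{3-[6-[(E)-2-carboxyethenyl]-2,3-dimethoxyphenoxy]-4-methoxyphenyl}prop-2-enoic acid (E,E-bis-cinnamic acid), via bis(arylidenemalonic acid) 5 (not isolated)
Conditions: malonic acid (6 equiv in all), piperidine (cat.), pyridine, 100 °C; then cold aq. HCl
Reagents that add atoms: malonic acid (second molecule of compound 4, for the second formyl group), OC(=O)CC(O)=O
Why: Knoevenagel condensation in the Doebner modification: each of the two non-enolisable aryl aldehyde groups condenses with its own molecule of malonic acid under piperidine catalysis and each adduct loses one CO2 in hot pyridine, which should deliver the conjugated E acid in both arms.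

Step 3
Reactants: 6 E,E-bis-cinnamic acid
Product: 8 6,7-dimethoxy-5-[(7-methoxy-2-oxo-2H-chromen-6-yl)oxy]-2H-chromen-2-one (tri-O-methyl bis-coumarin), via Z,Z-bis-cinnamic acid 7 (not isolated)
Conditions: (−)-riboflavin (C17H20N4O6, 2 × 5 mol%), O2 (1 atm), MeCN/MeOH 1:1 (0.01 M), blue LEDs (ca. 400–450 nm), rt
Reagents that add atoms: none
Why: Excited riboflavin first acts as a triplet sensitiser, turning each E-acrylic acid arm of 6 into the Z arm of 7 so that the carboxyl group lies beside an ortho C–H, and then as a one-electron oxidant that converts the methoxy-substituted arene into a radical cation; the carboxyl oxygen adds to the ortho carbon, a second oxidation with loss of the ring proton restores aromaticity, and O2 returns the reduced flavin to its resting form while ending up as H2O2. The closest known reaction type is the flavin-photocatalysed one-pot conversion of E-cinnamic acids into coumarins by photoisomerisation and dehydrogenative C–H lactonisation, run here on the two arms of one substrate. Both pyranone rings close in the same mode, a six-membered O–C(aryl) closure onto the sp2 carbon that becomes C8a (formally 6-endo-trig, the C4a–C8a bond lying inside the new ring), one unit after the other in the same flask. No stereocentre is created, and the Z geometry of each arm is absorbed into its lactone. The selectivity required is positional: in unit B the other ortho carbon already carries the aryloxy group, so a single C–H is available, and in unit A attack should prefer the open ortho carbon para to the aryloxy oxygen over the carbon wedged between side chain and diaryl ether. Each arene has a methoxy group para to its side chain, which keeps the oxidation potential within reach of the excited flavin, and methyl ethers expose neither a free phenol nor a weak C–H bond to the oxidant.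

Step 4
Reactants: 8 tri-O-methyl bis-coumarin
Product: 9 6,7-dihydroxy-5-[(7-hydroxy-2-oxo-2H-chromen-6-yl)oxy]-2H-chromen-2-one (CNP0197949.0)
Conditions: BBr3 (1 M in CH2Cl2, 9 equiv), CH2Cl2, −78 °C to rt; then H2O, 0 °C
Reagents that add atoms: none
Why: Lewis-acid cleavage of aryl methyl ethers: BBr3 complexes each methoxy oxygen and bromide removes the methyl group by SN2 attack, the aryl borates hydrolyse on quench, and neither the coumarin lactones nor the diaryl ether offers an sp3 carbon–oxygen bond for the same cleavage.

**Compound list**

1 | isovanillin (3-hydroxy-4-methoxybenzaldehyde) | O=Cc1ccc(OC)c(O)c1 | starting material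
2 | 2-fluoro-3,4-dimethoxybenzaldehyde | COc1ccc(C=O)c(F)c1OC | starting material
3 | 3-(6-formyl-2,3-dimethoxyphenoxy)-4-methoxybenzaldehyde | O=Cc1ccc(OC)c(Oc2c(OC)c(OC)ccc2C=O)c1 | intermediate
4 | malonic acid | OC(=O)CC(O)=O | starting material
5 | 2-{[3-[6-(2,2-dicarboxyethenyl)-2,3-dimethoxyphenoxy]-4-methoxyphenyl]methylidene}propanedioic acid (bis(arylidenemalonic acid), not isolated) | OC(=O)C(C(O)=O)=Cc1ccc(OC)c(Oc2c(OC)c(OC)ccc2C=C(C(O)=O)C(O)=O)c1 | intermediate
6 | (2E)-3-{3-[6-[(E)-2-carboxyethenyl]-2,3-dimethoxyphenoxy]-4-methoxyphenyl}prop-2-enoic acid (E,E-bis-cinnamic acid) | OC(=O)/C=C/c1ccc(OC)c(Oc2c(OC)c(OC)ccc2/C=C/C(O)=O)c1 | intermediate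
7 | (2Z)-3-{3-[6-[(Z)-2-carboxyethenyl]-2,3-dimethoxyphenoxy]-4-methoxyphenyl}prop-2-enoic acid (Z,Z-bis-cinnamic acid, not isolated) | OC(=O)/C=C\c1ccc(OC)c(Oc2c(OC)c(OC)ccc2/C=C\C(O)=O)c1 | intermediate
8 | 6,7-dimethoxy-5-[(7-methoxy-2-oxo-2H-chromen-6-yl)oxy]-2H-chromen-2-one (tri-O-methyl bis-coumarin) | O=c1ccc2cc(Oc3c(OC)c(OC)cc4oc(=O)ccc34)c(OC)cc2o1 | intermediate
9 | 6,7-dihydroxy-5-[(7-hydroxy-2-oxo-2H-chromen-6-yl)oxy]-2H-chromen-2-one (CNP0197949.0) | O=c1ccc2cc(Oc3c(O)c(O)cc4oc(=O)ccc34)c(O)cc2o1 | target

**Count**

Total step count: 4.
Longest linear sequence: 4 steps (1 or 2 → 3 → 6 → 8 → 9).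

**Steps most likely to fail**

Risk 1, step 3 (key step). The second lactonisation may stall once the flavin has bleached or the first coumarin unit screens the light. Without a β-substituent the Z acid stays conjugated, so the E/Z equilibrium is drained only by the cyclisation itself. The radical cation of unit B may be attacked at the ortho carbon that carries the aryloxy group, which would sever the diaryl ether, and singlet oxygen may erode the electron-rich arenes.

The fallback sets out from 6 and returns at 8, and needs no light, no alkene isomerisation and no O2. Hydrogenation of both alkenes (H2, Pd/C, THF/MeOH, rt) should give the saturated diacid 3-{3-[6-(2-carboxyethyl)-2,3-dimethoxyphenoxy]-4-methoxyphenyl}propanoic acid F1. Hypervalent iodine oxidation (PhI(OCOCF3)2, BF3·OEt2, CF3CO2H/CH2Cl2, 0 °C) is a known entry from 3-arylpropanoic acids with a para alkoxy group to 3,4-dihydrocoumarins, by ipso attack of the carboxyl group and 1,2-shift of the acyloxy oxygen to the free ortho carbon. It should give the bis-dihydrocoumarin 6,7-dimethoxy-5-[(7-methoxy-2-oxo-3,4-dihydro-2H-chromen-6-yl)oxy]-3,4-dihydro-2H-chromen-2-one F2. Dehydrogenation with DDQ in dioxane at reflux should then deliver 8.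

Risk 2, step 1. The addition–elimination may be slow, because the para methoxy group of 2 weakens the activating formyl group and the reacting carbon is flanked on both sides. Base-induced disproportionation of the aldehydes may then compete at the temperature required.

The fallback sets out from 1 and returns at 3, replacing the Meisenheimer pathway by copper catalysis. Bromination of 1 (Br2, NaOAc, Fe powder cat., AcOH) is known to occur between the hydroxyl and formyl groups and should give 2-bromo-3-hydroxy-4-methoxybenzaldehyde F3. O-Methylation (MeI, K2CO3, DMF) should give 2-bromo-3,4-dimethoxybenzaldehyde F4. Ullmann-type ether coupling of this bromide with a second equivalent of 1 (CuI, picolinic acid, K3PO4, DMSO, 90 °C) should give 3.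

Risk 3, step 4. Cleavage of the methoxy group flanked by two oxygen substituents may be incomplete, giving partially methylated mixtures, and the catechol of unit B may oxidise in air during isolation.

The fallback sets out from 3 and returns at 9. It exchanges the protecting groups before the rings are built, so that the last operation is a mild acetal hydrolysis. BBr3 (CH2Cl2, −78 °C to rt) on the robust dialdehyde 3 should give 3-(6-formyl-2,3-dihydroxyphenoxy)-4-hydroxybenzaldehyde F5. MOMCl with iPr2NEt (CH2Cl2, 0 °C to rt) should then give 3-[6-formyl-2,3-bis(methoxymethoxy)phenoxy]-4-(methoxymethoxy)benzaldehyde F6. Condensation with two molecules of 4 under the Knoevenagel–Doebner conditions of the route (work-up at pH 4) should give (2E)-3-{3-[6-[(E)-2-carboxyethenyl]-2,3-bis(methoxymethoxy)phenoxy]-4-(methoxymethoxy)phenyl}prop-2-enoic acid F7. The flavin photolactonisation of the route should convert this into 6,7-bis(methoxymethoxy)-5-{[7-(methoxymethoxy)-2-oxo-2H-chromen-6-yl]oxy}-2H-chromen-2-one F8, and HCl in MeOH at 40 °C should release 9.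

**Further compounds**

F1 | step 3 | 3-{3-[6-(2-carboxyethyl)-2,3-dimethoxyphenoxy]-4-methoxyphenyl}propanoic acid | OC(=O)CCc1ccc(OC)c(Oc2c(OC)c(OC)ccc2CCC(O)=O)c1
F2 | step 3 | 6,7-dimethoxy-5-[(7-methoxy-2-oxo-3,4-dihydro-2H-chromen-6-yl)oxy]-3,4-dihydro-2H-chromen-2-one | O=C1CCc2cc(Oc3c(OC)c(OC)cc4OC(=O)CCc34)c(OC)cc2O1
F3 | step 1 | 2-bromo-3-hydroxy-4-methoxybenzaldehyde | O=Cc1ccc(OC)c(O)c1Br
F4 | step 1 | 2-bromo-3,4-dimethoxybenzaldehyde | O=Cc1ccc(OC)c(OC)c1Br
F5 | step 4 | 3-(6-formyl-2,3-dihydroxyphenoxy)-4-hydroxybenzaldehyde | O=Cc1ccc(O)c(Oc2c(O)c(O)ccc2C=O)c1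
F6 | step 4 | 3-[6-formyl-2,3-bis(methoxymethoxy)phenoxy]-4-(methoxymethoxy)benzaldehyde | O=Cc1ccc(OCOC)c(Oc2c(OCOC)c(OCOC)ccc2C=O)c1
F7 | step 4 | (2E)-3-{3-[6-[(E)-2-carboxyethenyl]-2,3-bis(methoxymethoxy)phenoxy]-4-(methoxymethoxy)phenyl}prop-2-enoic acid | OC(=O)/C=C/c1ccc(OCOC)c(Oc2c(OCOC)c(OCOC)ccc2/C=C/C(O)=O)c1
F8 | step 4 | 6,7-bis(methoxymethoxy)-5-{[7-(methoxymethoxy)-2-oxo-2H-chromen-6-yl]oxy}-2H-chromen-2-one | O=c1ccc2cc(Oc3c(OCOC)c(OCOC)cc4oc(=O)ccc34)c(OCOC)cc2o1
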